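| flask | X | J | E | remark | time |
|---|---|---|---|---|---|
| north | 3 M | 1.5 M | 7.5 mol% | run made earlier |  |
| green | 3.0 M | 1.50 M | 5 mol% |  | 2.0 h |
| blue | 0.80 M | 1.50 M | 5 mol% |  | 2.0 h |

- north (time / min: Q / %): 4.00: 2.6; 12.0: 9.6; 20.0: 14.9; 30.0: 23.2; 40.0: 27.1; 60.0: 33.1; 80.0: 36.1

(standard deviation of a reading: 0.5 percentage points)

- the average divides the monomer in chains by the number of chains begun, living and dead together
- the numbers in the tables scatter with a standard deviation of 0.5 percentage points
- the earlier runs do not show the number of chains; that part of a forecast is a guess
- no earlier run changes the charge of E; that part of a forecast is a guess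

- which of the two ends with the longer chains by the average number of monomer units in a chain (chains begun, living or dead) ("neither" if they lie within 10%) (green / blue / neither)
- average number of monomer units in a chain (chains begun, living or dead) at the end, green
- average number of monomer units in a chain (chains begun, living or dead) at the end, blue

1. In the north run, the reading of Q at 80.0 min leaves 63.9% of the charged X not in chains, yet Q rose by 3 percentage points over the last 20.0 min, against 6 points over the 20.0 min before. So the rise of Q is slowing, and the last reading serves as north's working level.

2. That reading gives north u = 4.81, the monomer units in chains per E charged. Let n be the average length (the number-average degree of polymerisation) and f the share of E used. If one E begins one chain, n = u/f, and u is a floor for n.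

3. Green differs from north in its E charge and its time. If Q scales with the E charge, green keeps u = 4.81. If Q keeps north's share, green reaches u = 7.22. My bracket on u for green is these two values; it bounds u, not n.

4. Blue carries more J per X than green, 1.88 against 0.500. With X changed, my bracket on u for blue runs from zero to 7.22, and my bet is green.

5. The forecast says green, with 6.3 (4 to 10) for green, more than 4.81 and less than 7.22, and 1.2 (0 to 3.5) for blue: “roughly 6 units per chain if every E starts one”.

6. The simulation gives green, with 7.31 for green and 2.31 for blue.

    Z → G (k = 8.50 × 10⁻⁴ s⁻¹)
    J + X → L (k = 4.30 × 10⁻⁴ M⁻¹ s⁻¹)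
    X + Z → Q + Z, rate k3*[Z]*[X] (k = 0.00440 M⁻¹ s⁻¹)
    X + E → Z + Q (k = 2.10 × 10⁻⁴ M⁻¹ s⁻¹)

7. At the end, green has u = 5.98, inside the bracket on u, and f = 81.8%, so n = 7.31. Blue has u = 0.647 and f = 28.0%, so n = 2.31. Green has not come to rest: by 20.0 h its E falls from 18% to 0.0210%, Q goes from 29.9% to 34.0%, and n drops to 6.81. Blue moves less: Q goes from 3.24% to 3.34%, and n drops to 2.24.

8. A neighbour of green, the same flask with 1.2 mol% of E, gets the bracket on u of 4.81 to 30.1. That neighbour ends with Q at 9.71%, so u = 8.09, and n = 8.97.

Readings and results are simulated from invented constants; the scatter is artificial.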